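**Retrosynthetic overview**
- Target ⇒ its upper-unit 5,7,3',4'-tetrabenzyl ether; the last step is hydrogenolysis only.
- Key disconnection: the interflavan C4 (ring C)–C8 (ring D) bond ⇒ the C4 flavan-4-ylium cation of a benzyl-protected 2,3-cis-leucocyanidin (extension unit) plus fully unprotected EGCG (starter unit). This is the carbocation/quinone-methide capture by which the plant is presumed to join flavan-3-ol units; attack anti to the 3-OH sets 4β.
- The protected leucocyanidin ⇒ tetra-O-benzylepicatechin (DDQ oxidation of C4–H) ⇒ (−)-epicatechin.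
- Rings: none is closed in the route. Both pyran rings (ring C, ring F), the gallate and the four C2/C3 stereocentres are bought intact in (−)-epicatechin and EGCG. The only skeleton-forming event is the biosynthesis-type union of the two flavan ring systems, which also creates the fifth stereocentre (C4).

Assumption: the SMILES is read as (−)-epicatechin-(4β→8)-(−)-epigallocatechin 3-O-gallate, upper unit 2R,3R,4R (2,3-cis, 3,4-trans), lower unit 2R,3R.

**Step 1**
Reactants: 1 (−)-epicatechin
Product: 2 tetra-O-benzyl-(−)-epicatechin [(2R,3R)-5,7,3',4'-tetrakis(benzyloxy)flavan-3-ol; 3-OH free]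
Conditions: BnBr (4.4 equiv), K2CO3 (5 equiv), DMF, 0 °C → rt, Ar
Reagents that add atoms: benzyl bromide (BrCc1ccccc1)
Why: Williamson ether synthesis in which K2CO3 deprotonates only the four phenols and not the secondary 3-OH, so O-benzylation stops at the tetra-ether, the low temperature limits C-benzylation of ring A and C2 epimerisation, and no stereocentre is touched.

**Step 2**
Reactants: 2 tetra-O-benzyl-(−)-epicatechin
Product: 4 tetra-O-benzyl-2,3-cis-leucocyanidin [(2R,3R,4S)-5,7,3',4'-tetrakis(benzyloxy)flavan-3,4-diol; 4β-OH], via flavan-4-ylium DDQH ion pair 3 (not isolated)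
Conditions: DDQ (1.5 equiv), CH2Cl2/H2O (20:1), rt
Reagents that add atoms: water (O)
Why: DDQ benzylic oxidation by hydride abstraction, in which the 5,7-dibenzyloxy ring A and O1 make C4–H the most hydridic position, DDQ takes the hydride to leave ion pair 3, water adds to the cation anti to the α-oriented 3-OH and 2-aryl groups to give the 3,4-trans (4β) alcohol while the DDQH anion is protonated to the hydroquinone, and the C4 configuration of 4 is of no consequence because the centre is ionised again in step 3.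

**Step 3**
Reactants: 4 tetra-O-benzyl-2,3-cis-leucocyanidin; 5 (−)-epigallocatechin 3-O-gallate (EGCG)
Product: 7 epicatechin-(4β→8)-EGCG 5,7,3',4'-tetra-O-benzyl ether (benzyl groups on the upper unit only; upper unit 2R,3R; 4β interflavan bond; lower unit 2R,3R), via flavan-4-ylium tosylate ion pair 6 (not isolated)
Conditions: 5 (5 equiv), p-toluenesulfonic acid monohydrate (0.2 equiv), THF, 0 °C, slow addition of 4 over 2 h, then rt, Ar
Reagents that add atoms: none
Why: Proposed new method: an acid-catalysed SN1 Friedel–Crafts condensation of a flavan-3,4-diol with a wholly unprotected flavan-3-ol gallate, in which TsOH ionises the ortho/para-alkoxy-activated C4–OH of 4 to the flavan-4-ylium tosylate 6 (the benzyl-protected counterpart of the cation that the extension unit is presumed to form in the plant), the free phloroglucinol-type ring A of 5 (in fivefold excess, which suppresses self-condensation of 4 and double alkylation) is the most nucleophilic carbon present and attacks through C8, loss of the ring proton returns TsOH, and approach anti to the α-face 3-OH/2-aryl pair sets the new C4 centre as 4β (3,4-trans; 4R once the benzyl groups are removed); the closest known reactions are the acid-promoted condensation of free-phenolic leucocyanidin and catechin to procyanidin B3 and the silyl-triflate- or clay-promoted couplings of benzylated C4-oxygenated epicatechins with benzylated flavan-3-ols.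

**Step 4**
Reactants: 7 epicatechin-(4β→8)-EGCG 5,7,3',4'-tetra-O-benzyl ether
Product: 8 (−)-epicatechin-(4β→8)-(−)-epigallocatechin 3-O-gallate (CNP0246304.2)
Conditions: H2 (1 atm), Pd(OH)2 on carbon (20 wt%), THF/MeOH/H2O (20:1:1), rt
Reagents that add atoms: none
Why: Catalytic hydrogenolysis of the four aryl benzyl ethers under neutral conditions, which leaves the gallate ester, the acid- and base-sensitive interflavan bond and all five stereocentres untouched.

**Compound list**
1 | (−)-epicatechin, (2R,3R) | O[C@@H]1Cc2c(O)cc(O)cc2O[C@@H]1c1ccc(O)c(O)c1 | starting material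
2 | tetra-O-benzyl-(−)-epicatechin, (2R,3R)-5,7,3',4'-tetrakis(benzyloxy)flavan-3-ol | O[C@@H]1Cc2c(OCc3ccccc3)cc(OCc3ccccc3)cc2O[C@@H]1c1ccc(OCc2ccccc2)c(OCc2ccccc2)c1 | intermediate
3 | (2R,3R)-5,7,3',4'-tetrakis(benzyloxy)-3-hydroxyflavan-4-ylium 2,3-dichloro-5,6-dicyano-4-hydroxyphenolate, the ion pair left by hydride transfer from C4 of 2 to DDQ (not isolated) | O[C@@H]1[CH+]c2c(OCc3ccccc3)cc(OCc3ccccc3)cc2O[C@@H]1c1ccc(OCc2ccccc2)c(OCc2ccccc2)c1.N#Cc1c(O)c(Cl)c(Cl)c([O-])c1C#N | intermediate
4 | tetra-O-benzyl-2,3-cis-leucocyanidin, (2R,3R,4S)-5,7,3',4'-tetrakis(benzyloxy)flavan-3,4-diol (4β-OH) | O[C@H]1c2c(OCc3ccccc3)cc(OCc3ccccc3)cc2O[C@H](c2ccc(OCc3ccccc3)c(OCc3ccccc3)c2)[C@@H]1O | intermediate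
5 | (−)-epigallocatechin 3-O-gallate (EGCG), (2R,3R) | O=C(O[C@@H]1Cc2c(O)cc(O)cc2O[C@@H]1c1cc(O)c(O)c(O)c1)c1cc(O)c(O)c(O)c1 | starting material
6 | (2R,3R)-5,7,3',4'-tetrakis(benzyloxy)-3-hydroxyflavan-4-ylium p-toluenesulfonate, the ion pair formed when TsOH ionises the 4-OH of 4 (not isolated) | O[C@@H]1[CH+]c2c(OCc3ccccc3)cc(OCc3ccccc3)cc2O[C@@H]1c1ccc(OCc2ccccc2)c(OCc2ccccc2)c1.Cc1ccc(S(=O)(=O)[O-])cc1 | intermediate
7 | epicatechin-(4β→8)-EGCG 5,7,3',4'-tetra-O-benzyl ether (upper unit 2R,3R, 4β-linked, 3,4-trans; lower unit 2R,3R) | O=C(O[C@@H]1Cc2c(O)cc(O)c([C@H]3c4c(OCc5ccccc5)cc(OCc5ccccc5)cc4O[C@H](c4ccc(OCc5ccccc5)c(OCc5ccccc5)c4)[C@@H]3O)c2O[C@@H]1c1cc(O)c(O)c(O)c1)c1cc(O)c(O)c(O)c1 | intermediate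
8 | (−)-epicatechin-(4β→8)-(−)-epigallocatechin 3-O-gallate (CNP0246304.2; upper unit 2R,3R,4R; lower unit 2R,3R) | O=C(O[C@@H]1Cc2c(O)cc(O)c([C@H]3c4c(O)cc(O)cc4O[C@H](c4ccc(O)c(O)c4)[C@@H]3O)c2O[C@@H]1c1cc(O)c(O)c(O)c1)c1cc(O)c(O)c(O)c1 | target

**Step count**
Total step count: 4.
Longest linear sequence: 4 steps (1 → 2 → 4 → 7 → 8); 5 enters unmodified at step 3.

**Steps most likely to fail, with fallbacks**

Step 3 (highest risk). Unprotected 5 may be attacked partly through C6, giving the 4→6 isomer as the expected minor product. Compound 7 may be alkylated a second time, and 4 may self-condense through its own ring A. The fallback masks the nucleophile so that the regiochemistry is no longer in question. It sets out from 5 and comes back to the route at 8. Exhaustive O-benzylation of 5 (BnBr, K2CO3, DMF; a modest yield is affordable because 5 is cheap) gives octa-O-benzyl-EGCG F1, whose ring A reacts only through C8. Coupling of F1 (3 equiv) with 4 under trimethylsilyl triflate in CH2Cl2 at −78 °C gives the dodeca-O-benzyl dimer F2. Hydrogenolysis of F2 (H2, Pd(OH)2 on carbon) gives 8 directly.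

Step 2. Compound 4 may be over-oxidised to the 4-ketone, and the acid-labile benzylic alcohol may be lost on silica. The fallback by-passes the diol altogether. It sets out from 2 and comes back at 7. DDQ oxidation of 2 in dry CH2Cl2 with 2-ethoxyethanol as the trap gives the 4β-(2-ethoxyethoxy) ether F3, a stable mixed ether that cannot be oxidised further. Under the acid of step 3, F3 loses 2-ethoxyethanol, forms the same tosylate ion pair 6 and gives 7 with 5.

Step 1. Ring A may be C-benzylated, the polyphenoxide may epimerise at C2, and the yield may be modest. The fallback never exposes a free polyphenoxide. It sets out from 1 and comes back at 2. Ac2O/pyridine gives penta-O-acetyl-(−)-epicatechin F4. NaH, BnCl and a measured amount of water in DMF cleave the aryl acetates one at a time and benzylate each phenoxide as it is released, giving 3-O-acetyl-tetra-O-benzylepicatechin F5. K2CO3 in MeOH/THF removes the 3-acetate to give 2.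

**Further compounds**
F1 | step 3 | octa-O-benzyl-EGCG, (2R,3R) | O=C(O[C@@H]1Cc2c(OCc3ccccc3)cc(OCc3ccccc3)cc2O[C@@H]1c1cc(OCc2ccccc2)c(OCc2ccccc2)c(OCc2ccccc2)c1)c1cc(OCc2ccccc2)c(OCc2ccccc2)c(OCc2ccccc2)c1
F2 | step 3 | dodeca-O-benzyl epicatechin-(4β→8)-EGCG (all twelve phenols benzylated, upper 3-OH free) | O=C(O[C@@H]1Cc2c(OCc3ccccc3)cc(OCc3ccccc3)c([C@H]3c4c(OCc5ccccc5)cc(OCc5ccccc5)cc4O[C@H](c4ccc(OCc5ccccc5)c(OCc5ccccc5)c4)[C@@H]3O)c2O[C@@H]1c1cc(OCc2ccccc2)c(OCc2ccccc2)c(OCc2ccccc2)c1)c1cc(OCc2ccccc2)c(OCc2ccccc2)c(OCc2ccccc2)c1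
F3 | step 2 | tetra-O-benzyl-4β-(2-ethoxyethoxy)epicatechin, (2R,3R,4S) | CCOCCO[C@H]1c2c(OCc3ccccc3)cc(OCc3ccccc3)cc2O[C@H](c2ccc(OCc3ccccc3)c(OCc3ccccc3)c2)[C@@H]1O
F4 | step 1 | penta-O-acetyl-(−)-epicatechin, (2R,3R) | CC(=O)O[C@@H]1Cc2c(OC(C)=O)cc(OC(C)=O)cc2O[C@@H]1c1ccc(OC(C)=O)c(OC(C)=O)c1
F5 | step 1 | 3-O-acetyl-5,7,3',4'-tetra-O-benzyl-(−)-epicatechin, (2R,3R) | CC(=O)O[C@@H]1Cc2c(OCc3ccccc3)cc(OCc3ccccc3)cc2O[C@@H]1c1ccc(OCc2ccccc2)c(OCc2ccccc2)c1
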